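**Strategy.** The route rests on cutting the dihydropyran ring across two opposite edges: the enol-ether O–C(sp2) bond and the C–C bond joining the O-bearing quaternary carbon to the ring-fusion CH, which is also a bond of the ten-membered carbocycle. Read this way the pyran is a formal [4+2] adduct of a methyl ketone C=O with an ortho-fluoroaryl ketone enolate. One base-mediated operation, macro-aldol addition followed by SNAr of the new tertiary alkoxide on the aryl fluoride, closes the ten-membered ring and the pyranone and sets both ring-fusion stereocentres. Its precursor is an open-chain (Z)-alkenyl diketone on a 2-fluoro-4,6-dimethoxy-3-isobutyrylphenyl core; the extra C=O and the aromaticity are removed afterwards.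

Key step: step 14

Remark: the macrocyclic intermediates 24–28 are named on the chromane skeleton; the eight-carbon bridge from C2 to C3 is numbered 1'–8' starting at C2 (bridge = C2–CH2–CH2–CH[C(CH3)2OTBS]–CH=CH–CH(CH3)–CH2–CH2–C3; TBS = tert-butyldimethylsilyl).

Step 1
Reactants: 1 1-fluoro-3,5-dimethoxybenzene; 2 2-methylpropanoyl chloride
Product: 3 1-(2-fluoro-4,6-dimethoxyphenyl)-2-methylpropan-1-one
Conditions: AlCl3, CH2Cl2, 0 °C
Reagents that add atoms: none
Why: Friedel–Crafts acylation should go to the carbon ortho to fluorine and para to one methoxy group, the site between the two methoxy groups being the more hindered one.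

Step 2
Reactants: 3 1-(2-fluoro-4,6-dimethoxyphenyl)-2-methylpropan-1-one; 4 3-chloropropanoyl chloride
Product: 5 3-chloro-1-[2-fluoro-4,6-dimethoxy-3-(2-methylpropanoyl)phenyl]propan-1-one
Conditions: AlCl3, ClCH2CH2Cl, 0 → 23 °C
Reagents that add atoms: none
Why: A second Friedel–Crafts acylation should follow the 4,6-diacylation pattern of resorcinol dimethyl ethers (ortho to F, para to OMe, meta to the first acyl group), which places fluorine between two carbonyl groups.

Step 3
Reactants: 5 3-chloro-1-[2-fluoro-4,6-dimethoxy-3-(2-methylpropanoyl)phenyl]propan-1-one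
Product: 6 1-[2-fluoro-4,6-dimethoxy-3-(2-methylpropanoyl)phenyl]prop-2-en-1-one
Conditions: Et3N, CH2Cl2, 0 °C
Reagents that add atoms: none
Why: E1cB dehydrochlorination of the β-chloro ketone should give the aryl vinyl ketone, and a tertiary amine cannot displace the activated fluoride.

Step 4
Reactants: 7 (R)-4-benzyl-3-propanoyl-1,3-oxazolidin-2-one; 8 3-iodoprop-1-ene
Product: 10 (R)-4-benzyl-3-[(S)-2-methylpent-4-enoyl]-1,3-oxazolidin-2-one, via sodium Z-enolate 9 (not isolated)
Conditions: NaHMDS, THF, −78 °C; then 8, −78 → −45 °C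
Reagents that add atoms: none
Why: Evans asymmetric alkylation: the chelated Z-enolate is allylated on the face opposite the benzyl group, which sets the (S)-methyl stereocentre that becomes the CH–CH3 of the carbocycle.

Step 5
Reactants: 10 (R)-4-benzyl-3-[(S)-2-methylpent-4-enoyl]-1,3-oxazolidin-2-one
Product: 11 (S)-2-methylpent-4-en-1-ol
Conditions: LiBH4, H2O (1 equiv), Et2O, 0 °C
Reagents that add atoms: none
Why: Reductive cleavage of the imide by borohydride should release the primary alcohol without touching the α-stereocentre or the alkene.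

Step 6
Reactants: 11 (S)-2-methylpent-4-en-1-ol
Product: 12 (S)-5-iodo-4-methylpent-1-ene
Conditions: I2, PPh3, imidazole, CH2Cl2, 0 → 23 °C
Reagents that add atoms: iodine, II
Why: Appel-type (Garegg–Samuelsson) iodination replaces the primary hydroxyl by SN2 and leaves the adjacent stereocentre untouched.

Step 7
Reactants: 12 (S)-5-iodo-4-methylpent-1-ene
Product: 13 [(S)-2-methylpent-4-en-1-yl]triphenylphosphonium iodide
Conditions: PPh3, MeCN, 85 °C
Reagents that add atoms: triphenylphosphine, c1ccc(cc1)P(c1ccccc1)c1ccccc1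
Why: SN2 quaternisation of the β-branched primary iodide should give the Wittig salt.

Step 8
Reactants: 14 ethyl 3-hydroxy-3-methylbutanoate
Product: 15 ethyl 3-[(tert-butyldimethylsilyl)oxy]-3-methylbutanoate
Conditions: TBSOTf, 2,6-lutidine, CH2Cl2, 0 → 23 °C
Reagents that add atoms: tert-butyldimethylsilyl triflate, CC(C)(C)[Si](C)(C)OS(=O)(=O)C(F)(F)F
Why: Silylation with the silyl triflate is the standard way to protect a tertiary alcohol; the ether must later prevent hemiketal formation with the methyl ketone.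

Step 9
Reactants: 15 ethyl 3-[(tert-butyldimethylsilyl)oxy]-3-methylbutanoate
Product: 16 3-[(tert-butyldimethylsilyl)oxy]-3-methylbutanal
Conditions: DIBAL-H (1.05 equiv), CH2Cl2, −78 °C; Rochelle salt
Reagents that add atoms: none
Why: DIBAL half-reduction at −78 °C stops at the aldehyde because the tetrahedral aluminate survives until work-up.

Step 10
Reactants: 16 3-[(tert-butyldimethylsilyl)oxy]-3-methylbutanal; 17 but-3-en-2-one
Product: 18 (S)-2-{2-[(tert-butyldimethylsilyl)oxy]propan-2-yl}-5-oxohexanal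
Conditions: (S)-2-[methoxy(diphenyl)methyl]pyrrolidine (10 mol%), ethyl 3,4-dihydroxybenzoate (20 mol%), neat, 4 °C
Reagents that add atoms: none
Why: Enamine-catalysed asymmetric Michael addition: the anti E-enamine should be attacked by the enone on the face away from the diphenylmethoxymethyl group, giving the (S)-aldehyde, which becomes the (R)-CH carrying the hydroxyisopropyl group.

Step 11
Reactants: 13 [(S)-2-methylpent-4-en-1-yl]triphenylphosphonium iodide; 18 (S)-2-{2-[(tert-butyldimethylsilyl)oxy]propan-2-yl}-5-oxohexanal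
Product: 20 (5R,6Z,8S)-5-{2-[(tert-butyldimethylsilyl)oxy]propan-2-yl}-8-methylundeca-6,10-dien-2-one, via phosphorus ylide 19 (not isolated)
Conditions: NaHMDS, THF, 0 °C; then 18, −78 → −20 °C
Reagents that add atoms: none
Why: Salt-free Wittig olefination with a non-stabilised ylide should give the (Z)-alkene through the kinetic cis-oxaphosphetane; the aldehyde reacts far faster than the methyl ketone and both allylic stereocentres should survive at low temperature.

Step 12
Reactants: 20 (5R,6Z,8S)-5-{2-[(tert-butyldimethylsilyl)oxy]propan-2-yl}-8-methylundeca-6,10-dien-2-one; 6 1-[2-fluoro-4,6-dimethoxy-3-(2-methylpropanoyl)phenyl]prop-2-en-1-one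
Product: 21 (2E,5S,6Z,8R)-8-{2-[(tert-butyldimethylsilyl)oxy]propan-2-yl}-1-[2-fluoro-4,6-dimethoxy-3-(2-methylpropanoyl)phenyl]-5-methyldodeca-2,6-diene-1,11-dione
Conditions: Hoveyda–Grubbs II (5 mol%), CH2Cl2, 40 °C
Reagents that add atoms: none
Why: Olefin cross-metathesis between the terminal alkene and the enone should give the (E)-enone, while the (Z)-alkene flanked by two branched allylic carbons is too hindered to react.

Step 13
Reactants: 21 (2E,5S,6Z,8R)-8-{2-[(tert-butyldimethylsilyl)oxy]propan-2-yl}-1-[2-fluoro-4,6-dimethoxy-3-(2-methylpropanoyl)phenyl]-5-methyldodeca-2,6-diene-1,11-dione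
Product: 22 (5S,6Z,8R)-8-{2-[(tert-butyldimethylsilyl)oxy]propan-2-yl}-1-[2-fluoro-4,6-dimethoxy-3-(2-methylpropanoyl)phenyl]-5-methyldodec-6-ene-1,11-dione
Conditions: [(Ph3P)CuH]6 (0.4 equiv), H2O (5 equiv), benzene/THF, 23 °C
Reagents that add atoms: none
Why: Stryker conjugate reduction delivers hydride only to the enone β-carbon, so isolated alkenes, ketones and the aryl fluoride should remain.

Step 14
Reactants: 22 (5S,6Z,8R)-8-{2-[(tert-butyldimethylsilyl)oxy]propan-2-yl}-1-[2-fluoro-4,6-dimethoxy-3-(2-methylpropanoyl)phenyl]-5-methyldodec-6-ene-1,11-dione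
Product: 24 (2R,3R)-5,7-dimethoxy-2-methyl-8-(2-methylpropanoyl)chroman-4-one with C2 and C3 joined by the (3'R,4'Z,6'S)-3'-{2-[(tert-butyldimethylsilyl)oxy]propan-2-yl}-6'-methyloct-4'-ene-1',8'-diyl bridge (2-methyl trans to 3-H), via potassium aldolate 23 (not isolated)
Conditions: KHMDS (1.1 equiv), THF (0.5 mM), −78 → 23 °C; aq. NH4Cl
Reagents that add atoms: none
Why: KHMDS sets up freely equilibrating potassium enolates, and of all reversible aldolates only the one formed when the aryl-ketone (Z)-enolate carbon adds to the methyl ketone (10-(enolexo)-exo-trig aldol closing the carbocycle) places its tertiary alkoxide six atoms from the C–F carbon, so it alone is drained by irreversible SNAr (6-exo-trig addition–elimination through a Meisenheimer complex, fluoride activated by the two ortho acyl groups) that closes the pyranone. The closest known reaction type is the tandem aldol/SNAr annulation of ortho-fluoroaryl ketones to 2,2-disubstituted chroman-4-ones, here run intramolecularly as a macrocyclisation under Curtin–Hammett control. The product-like SNAr transition state decides the quaternary O-bearing carbon: the (Z)-alkene with minimised allylic strain holds both chains on one face with the bulky silyloxyisopropyl and the methyl group outside the forming ring, and the trans ring fusion (2-methyl anti to 3-H) is expected to be the less strained arrangement. The ring-fusion CH is α to the new ketone and should therefore equilibrate under the reaction conditions to this trans isomer. The step needs intramolecular over intermolecular aldol/SNAr, which high dilution secures, and reaction of the methylene ketone rather than the isopropyl ketone, whose enolate would have to join two fully substituted carbons.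

Step 15
Reactants: 24 the macrocyclic (2R,3R)-chroman-4-one
Product: 25 (2R,3S)-4-hydroxy-5,7-dimethoxy-2-methyl-8-(2-methylpropanoyl)chromane with the same C2–C3 bridge (either C4 epimer)
Conditions: NaBH4, MeOH/THF, 0 °C
Reagents that add atoms: none
Why: Borohydride should reduce the planar cyclic aryl ketone and spare the twisted, doubly ortho-substituted isopropyl ketone; the new carbinol centre is removed in the next step.

Step 16
Reactants: 25 the macrocyclic chroman-4-ol
Product: 26 (2R,3S)-5,7-dimethoxy-2-methyl-8-(2-methylpropanoyl)chromane with the same C2–C3 bridge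
Conditions: Et3SiH (5 equiv), TFA (3 equiv), CH2Cl2, −20 °C
Reagents that add atoms: none
Why: Ionic hydrogenation: the electron-rich benzylic alcohol ionises under mild acid and the cation is trapped by silane hydride, which turns the former linker carbonyl into the CH2 of the target.

Step 17
Reactants: 26 the macrocyclic 5,7-dimethoxychromane
Product: 27 (2R,3S)-5,7-dihydroxy-2-methyl-8-(2-methylpropanoyl)chromane with the same C2–C3 bridge
Conditions: NaSEt (8 equiv), DMF, 120 °C; aq. NH4Cl
Reagents that add atoms: none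
Why: Thiolate SN2 O-demethylation cleaves the methoxy groups ortho and para to the acyl group, whereas the tertiary alkyl aryl ether and the silyl ether are not open to SN2 attack.

Step 18
Reactants: 27 the macrocyclic 5,7-dihydroxychromane
Product: 29 the target carrying a TBS ether on its tertiary alcohol, via C6-monomethyl phenol 28 (not isolated)
Conditions: NaOMe (3.5 equiv), MeI (2.5 equiv), MeOH, 0 → 23 °C; dilute HCl
Reagents that add atoms: iodomethane, CI
Why: Dearomative double C-methylation of the phloroglucinol-type phenoxide at the only unsubstituted ring carbon (between the two phenoxide oxygens), as in filicinic and syncarpic acid chemistry, should give the gem-dimethyl enolised triketone core; no stereocentre is involved.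

Step 19
Reactants: 29 the O-TBS ether of the target
Product: 30 CNP0564661.1 (target)
Conditions: HF·pyridine, THF/pyridine, 0 → 23 °C
Reagents that add atoms: none
Why: Fluoride-driven desilylation should free the tertiary alcohol without affecting the vinylogous ester, the enol or the (Z)-alkene.

**Compound list**

1 | 1-fluoro-3,5-dimethoxybenzene | COc1cc(F)cc(OC)c1 | starting material
2 | 2-methylpropanoyl chloride | CC(C)C(=O)Cl | starting material
3 | 1-(2-fluoro-4,6-dimethoxyphenyl)-2-methylpropan-1-one | CC(C)C(=O)c1c(F)cc(OC)cc1OC | intermediate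
4 | 3-chloropropanoyl chloride | ClCCC(=O)Cl | starting material
5 | 3-chloro-1-[2-fluoro-4,6-dimethoxy-3-(2-methylpropanoyl)phenyl]propan-1-one | CC(C)C(=O)c1c(F)c(C(=O)CCCl)c(OC)cc1OC | intermediate
6 | 1-[2-fluoro-4,6-dimethoxy-3-(2-methylpropanoyl)phenyl]prop-2-en-1-one | C=CC(=O)c1c(F)c(C(=O)C(C)C)c(OC)cc1OC | intermediate
7 | (R)-4-benzyl-3-propanoyl-1,3-oxazolidin-2-one | CCC(=O)N1[C@H](Cc2ccccc2)COC1=O | starting material
8 | 3-iodoprop-1-ene | C=CCI | starting material
9 | sodium (Z)-enolate of 7 | C/C=C(\[O-])N1[C@H](Cc2ccccc2)COC1=O.[Na+] | intermediate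
10 | (R)-4-benzyl-3-[(S)-2-methylpent-4-enoyl]-1,3-oxazolidin-2-one | C=CC[C@H](C)C(=O)N1[C@H](Cc2ccccc2)COC1=O | intermediate
11 | (S)-2-methylpent-4-en-1-ol | C=CC[C@H](C)CO | intermediate
12 | (S)-5-iodo-4-methylpent-1-ene | C=CC[C@H](C)CI | intermediate
13 | [(S)-2-methylpent-4-en-1-yl]triphenylphosphonium iodide | C=CC[C@H](C)C[P+](c1ccccc1)(c1ccccc1)c1ccccc1.[I-] | intermediate
14 | ethyl 3-hydroxy-3-methylbutanoate | CCOC(=O)CC(C)(C)O | starting material
15 | ethyl 3-[(tert-butyldimethylsilyl)oxy]-3-methylbutanoate | CCOC(=O)CC(C)(C)O[Si](C)(C)C(C)(C)C | intermediate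
16 | 3-[(tert-butyldimethylsilyl)oxy]-3-methylbutanal | O=CCC(C)(C)O[Si](C)(C)C(C)(C)C | intermediate
17 | but-3-en-2-one | C=CC(C)=O | starting material
18 | (S)-2-{2-[(tert-butyldimethylsilyl)oxy]propan-2-yl}-5-oxohexanal | CC(=O)CC[C@H](C=O)C(C)(C)O[Si](C)(C)C(C)(C)C | intermediate
19 | [(S)-2-methylpent-4-en-1-ylidene]triphenylphosphorane | C=CC[C@H](C)C=P(c1ccccc1)(c1ccccc1)c1ccccc1 | intermediate
20 | (5R,6Z,8S)-5-{2-[(tert-butyldimethylsilyl)oxy]propan-2-yl}-8-methylundeca-6,10-dien-2-one | CC(=O)CC[C@@H](C(C)(C)O[Si](C)(C)C(C)(C)C)/C=C\[C@@H](C)CC=C | intermediate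
21 | (2E,5S,6Z,8R)-8-{2-[(tert-butyldimethylsilyl)oxy]propan-2-yl}-1-[2-fluoro-4,6-dimethoxy-3-(2-methylpropanoyl)phenyl]-5-methyldodeca-2,6-diene-1,11-dione | CC(=O)CC[C@@H](C(C)(C)O[Si](C)(C)C(C)(C)C)/C=C\[C@@H](C)C/C=C/C(=O)c1c(F)c(C(=O)C(C)C)c(OC)cc1OC | intermediate
22 | (5S,6Z,8R)-8-{2-[(tert-butyldimethylsilyl)oxy]propan-2-yl}-1-[2-fluoro-4,6-dimethoxy-3-(2-methylpropanoyl)phenyl]-5-methyldodec-6-ene-1,11-dione | CC(=O)CC[C@@H](C(C)(C)O[Si](C)(C)C(C)(C)C)/C=C\[C@@H](C)CCCC(=O)c1c(F)c(C(=O)C(C)C)c(OC)cc1OC | intermediate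
23 | potassium (1R,2R,5S,6Z,8R)-2-[2-fluoro-4,6-dimethoxy-3-(2-methylpropanoyl)benzoyl]-1,5-dimethyl-8-{2-[(tert-butyldimethylsilyl)oxy]propan-2-yl}cyclodec-6-en-1-olate | C[C@@]1([O-])CC[C@@H](C(C)(C)O[Si](C)(C)C(C)(C)C)/C=C\[C@@H](C)CC[C@H]1C(=O)c1c(F)c(C(=O)C(C)C)c(OC)cc1OC.[K+] | intermediate
24 | (2R,3R)-5,7-dimethoxy-2-methyl-8-(2-methylpropanoyl)chroman-4-one, C2 and C3 joined by the (3'R,4'Z,6'S)-3'-{2-[(tert-butyldimethylsilyl)oxy]propan-2-yl}-6'-methyloct-4'-ene-1',8'-diyl bridge | C[C@@]12CC[C@@H](C(C)(C)O[Si](C)(C)C(C)(C)C)/C=C\[C@@H](C)CC[C@H]1C(=O)c1c(OC)cc(OC)c(C(=O)C(C)C)c1O2 | intermediate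
25 | (2R,3S)-4-hydroxy-5,7-dimethoxy-2-methyl-8-(2-methylpropanoyl)chromane with the same bridge (C4 epimers) | C[C@@]12CC[C@@H](C(C)(C)O[Si](C)(C)C(C)(C)C)/C=C\[C@@H](C)CC[C@H]1C(O)c1c(OC)cc(OC)c(C(=O)C(C)C)c1O2 | intermediate
26 | (2R,3S)-5,7-dimethoxy-2-methyl-8-(2-methylpropanoyl)chromane with the same bridge | C[C@@]12CC[C@@H](C(C)(C)O[Si](C)(C)C(C)(C)C)/C=C\[C@@H](C)CC[C@H]1Cc1c(OC)cc(OC)c(C(=O)C(C)C)c1O2 | intermediate
27 | (2R,3S)-5,7-dihydroxy-2-methyl-8-(2-methylpropanoyl)chromane with the same bridge | C[C@@]12CC[C@@H](C(C)(C)O[Si](C)(C)C(C)(C)C)/C=C\[C@@H](C)CC[C@H]1Cc1c(O)cc(O)c(C(=O)C(C)C)c1O2 | intermediate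
28 | (2R,3S)-5,7-dihydroxy-2,6-dimethyl-8-(2-methylpropanoyl)chromane with the same bridge | C[C@@]12CC[C@@H](C(C)(C)O[Si](C)(C)C(C)(C)C)/C=C\[C@@H](C)CC[C@H]1Cc1c(O)c(C)c(O)c(C(=O)C(C)C)c1O2 | intermediate
29 | O-TBS ether of the target (silyl ether on the hydroxyisopropyl group) | CC(C)C(=O)C1=C(O)C(C)(C)C(=O)C2=C1O[C@]1(C)CC[C@@H](C(C)(C)O[Si](C)(C)C(C)(C)C)/C=C\[C@@H](C)CC[C@H]1C2 | intermediate
30 | CNP0564661.1 | CC(C)C(=O)C1=C(O)C(C)(C)C(=O)C2=C1O[C@]1(C)CC[C@@H](C(C)(C)O)/C=C\[C@@H](C)CC[C@H]1C2 | target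

**Totals.** Total steps: 19. Longest linear sequence: 13 steps (7 → 30, steps 4–7 and 11–19).

**Steps most likely to fail**

1. Step 14 (key step). The ten-membered aldol closure may lose to intermolecular aldol/SNAr oligomerisation, and the remote stereocentres may select the face of the methyl ketone poorly. The fallback moves the ring closure to the alkene; it sets out from 6, 11 and 18 and comes back at 24. Cross-metathesis of 6 with 11 should give the (S,E)-enone alcohol F1. Stryker reduction should give the keto alcohol F2, Dess–Martin oxidation the aldehyde F3, and methylenation with Ph3P=CH2 at −78 °C the terminal alkene F4. Separately, chemoselective methylenation of the aldehyde group of 18 should give the vinyl ketone F5. The lithium enolate of F4 (LiHMDS, THF, −78 °C) is added to F5 and the aldolate closes by SNAr on warming to the open-chain diene chromanone F6; its C2 epimers are separated and C3 is equilibrated with DBU. Ring-closing metathesis with a Z-selective ruthenium catalyst under high dilution should then close the ten-membered ring and give 24.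

2. Step 10. Enamine formation from the neopentyl-type aldehyde may be slow, the silanolate may be lost by β-elimination, and the α-stereocentre of 18 may erode. The fallback takes the stereocentre from the chiral pool; it sets out from (R)-(+)-α-terpineol F7 and comes back at 18. Silylation (TBSOTf, 2,6-lutidine) should give the silyl ether F8. Ozonolysis (O3, then Me2S) opens the ring to the keto aldehyde F9. Morpholine should condense only with the aldehyde to give the enamine F10, and ozonolysis of the enamine C=C removes one carbon and should deliver 18.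

3. Step 16. The benzylic cation may lose a proton to give the 2H-chromene, which would scramble the ring-fusion CH, and the acid may cleave the tertiary silyl ether and ionise the alcohol. The fallback is a radical Barton–McCombie deoxygenation; it sets out from 25 and comes back at 26. 1,1'-Thiocarbonyldiimidazole with DMAP should give the imidazole-1-carbothioate F11, and Bu3SnH/AIBN in toluene at 80 °C should reduce it to 26.

Further compounds
F1 | step 14 | (S,E)-1-[2-fluoro-4,6-dimethoxy-3-(2-methylpropanoyl)phenyl]-6-hydroxy-5-methylhex-2-en-1-one | OC[C@@H](C)C/C=C/C(=O)c1c(F)c(C(=O)C(C)C)c(OC)cc1OC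
F2 | step 14 | (S)-1-[2-fluoro-4,6-dimethoxy-3-(2-methylpropanoyl)phenyl]-6-hydroxy-5-methylhexan-1-one | OC[C@@H](C)CCCC(=O)c1c(F)c(C(=O)C(C)C)c(OC)cc1OC
F3 | step 14 | (S)-6-[2-fluoro-4,6-dimethoxy-3-(2-methylpropanoyl)phenyl]-2-methyl-6-oxohexanal | O=C[C@@H](C)CCCC(=O)c1c(F)c(C(=O)C(C)C)c(OC)cc1OC
F4 | step 14 | (S)-1-[2-fluoro-4,6-dimethoxy-3-(2-methylpropanoyl)phenyl]-5-methylhept-6-en-1-one | C=C[C@@H](C)CCCC(=O)c1c(F)c(C(=O)C(C)C)c(OC)cc1OC
F5 | step 14 | (R)-5-{2-[(tert-butyldimethylsilyl)oxy]propan-2-yl}hept-6-en-2-one | CC(=O)CC[C@H](C=C)C(C)(C)O[Si](C)(C)C(C)(C)C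
F6 | step 14 | (2R,3R)-2-[(R)-3-{2-[(tert-butyldimethylsilyl)oxy]propan-2-yl}pent-4-en-1-yl]-5,7-dimethoxy-2-methyl-3-[(S)-3-methylpent-4-en-1-yl]-8-(2-methylpropanoyl)chroman-4-one | C[C@]1(CC[C@H](C=C)C(C)(C)O[Si](C)(C)C(C)(C)C)Oc2c(C(=O)C(C)C)c(OC)cc(OC)c2C(=O)[C@@H]1CC[C@H](C)C=C
F7 | step 10 | (R)-(+)-α-terpineol | CC1=CC[C@@H](CC1)C(C)(C)O
F8 | step 10 | (R)-tert-butyldimethyl{[2-(4-methylcyclohex-3-en-1-yl)propan-2-yl]oxy}silane | CC1=CC[C@@H](CC1)C(C)(C)O[Si](C)(C)C(C)(C)C
F9 | step 10 | (R)-3-{2-[(tert-butyldimethylsilyl)oxy]propan-2-yl}-6-oxoheptanal | CC(=O)CC[C@H](CC=O)C(C)(C)O[Si](C)(C)C(C)(C)C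
F10 | step 10 | (R,E)-5-{2-[(tert-butyldimethylsilyl)oxy]propan-2-yl}-7-(morpholin-4-yl)hept-6-en-2-one | CC(=O)CC[C@H](/C=C/N1CCOCC1)C(C)(C)O[Si](C)(C)C(C)(C)C
F11 | step 16 | O-(chroman-4-yl) 1H-imidazole-1-carbothioate of 25 | C[C@@]12CC[C@@H](C(C)(C)O[Si](C)(C)C(C)(C)C)/C=C\[C@@H](C)CC[C@H]1C(OC(=S)n1ccnc1)c1c(OC)cc(OC)c(C(=O)C(C)C)c1O2
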